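**Retrosynthetic overview**
- Final operation: an acyclic alkynyl hydroxy aldehyde that carries only the butenolide is closed twice in one pot. Gold-catalysed 5-endo-dig hydroalkoxylation of the C1≡C2 alkyne forms the dihydrofuran, and an intramolecular vinylogous aldol condensation (C5 aldehyde + butenolide γ-carbon C6) forms the ten-membered carbocycle. The ring enforces the C5=C6 geometry, and the same pot installs the 13-acetate.
- The acyclic precursor comes from a C8–C9 boron aldol (sets C8) between a methyl ynone and a formyl butenolide, a chelation-controlled MeMgBr addition (sets C10, 8,10-syn) and C8 methacryloylation.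
- Methyl ynone (C1–C5, C9, C10, C15): Sharpless epoxidation of methallyl alcohol (sets C4), acetylide opening, oxidation/acetalisation, Weinreb acylation.
- Formyl butenolide (C6–C8, C11–C13): vinyl carbomagnesiation/carboxylation of but-2-yne-1,4-diol, silylation, ozonolysis.
- Ring order: butenolide first (step 5), then dihydrofuran and carbocycle together (step 12).

Assumption: positions follow germacranolide numbering (C4 and C10 carry the methyls, C6 the lactone oxygen, C12 the lactone carbonyl, C13 the acetoxymethyl carbon); the SMILES decodes to 4S,8S,10R with C4 cis to C7 across C5=C6 (5E).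

**Route**

Step 1
Reactants: 1 2-methylprop-2-en-1-ol
Product: 2 (R)-(2-methyloxiran-2-yl)methanol
Conditions: Ti(OiPr)4 (5 mol %), D-(−)-diisopropyl tartrate (6 mol %), cumene hydroperoxide, 4 Å MS, CH2Cl2, −20 °C
Reagents that add atoms: cumene hydroperoxide CC(C)(OO)c1ccccc1
Why: Sharpless asymmetric epoxidation of a 2-substituted allylic alcohol, in which the D-(−)-tartrate catalyst delivers oxygen to the face that gives the R epoxide (the carbon that becomes C4).

Step 2
Reactants: 2 (R)-(2-methyloxiran-2-yl)methanol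
Product: 3 (S)-2-methylpent-4-yne-1,2-diol
Conditions: LiC≡CH·H2NCH2CH2NH2 (3 equiv), DMSO, 0 °C → rt; aq. NH4Cl
Reagents that add atoms: lithium acetylide [Li+].[C-]#C
Why: SN2 epoxide opening by acetylide at the CH2 terminus (Payne equilibration is degenerate for this epoxide), which touches no bond at the stereocentre, so R becomes S only through the change in CIP priorities.

Step 3
Reactants: 3 (S)-2-methylpent-4-yne-1,2-diol
Product: 5 (S)-1,1-dimethoxy-2-methylpent-4-yn-2-ol, via hydroxy aldehyde 4 (not isolated)
Conditions: IBX, EtOAc, 75 °C; filter; HC(OMe)3, MeOH, PPTS, rt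
Reagents that add atoms: trimethyl orthoformate COC(OC)OC
Why: IBX oxidation of the primary alcohol (tertiary OH inert, no glycol cleavage) followed at once by acid-catalysed acetalisation, which masks the sensitive α-hydroxy aldehyde without touching the quaternary stereocentre.

Step 4
Reactants: 5 (S)-1,1-dimethoxy-2-methylpent-4-yn-2-ol
Product: 6 (S)-6-hydroxy-7,7-dimethoxy-6-methylhept-3-yn-2-one
Conditions: n-BuLi (2.1 equiv), THF, −78 °C; MeC(O)N(OMe)Me, −78 → 0 °C; aq. NH4Cl
Reagents that add atoms: N-methoxy-N-methylacetamide CC(=O)N(C)OC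
Why: Weinreb ketone synthesis, in which the alkoxide–acetylide dianion is C-acylated and the chelated tetrahedral intermediate prevents over-addition, giving the methyl ynone.

Step 5
Reactants: 7 but-2-yne-1,4-diol
Product: 8 3-(hydroxymethyl)-4-vinylfuran-2(5H)-one
Conditions: CH2=CHMgCl (4 equiv), THF–toluene, 70 °C; CO2, −20 °C → rt; 2 M HCl
Reagents that add atoms: vinylmagnesium chloride C=C[Mg]Cl; carbon dioxide O=C=O
Why: Alkoxide-directed anti-carbomagnesiation of the propargylic alcohol places vinyl on one alkyne carbon and magnesium on the other, cis to the chelating CH2O, so carboxylation and acidification give the cis hydroxy acid that lactonises to the butenolide (the diol is symmetric, so only one product is possible).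

Step 6
Reactants: 8 3-(hydroxymethyl)-4-vinylfuran-2(5H)-one
Product: 9 3-[(tert-butyldimethylsilyloxy)methyl]-4-vinylfuran-2(5H)-one
Conditions: TBSCl, imidazole, CH2Cl2, 0 °C
Reagents that add atoms: tert-butyldimethylsilyl chloride CC(C)(C)[Si](C)(C)Cl
Why: Standard silylation of the primary alcohol, needed so that the C13 oxygen neither forms a lactol with the coming aldehyde nor competes in the later acylation.

Step 7
Reactants: 9 3-[(tert-butyldimethylsilyloxy)methyl]-4-vinylfuran-2(5H)-one
Product: 10 4-[(tert-butyldimethylsilyloxy)methyl]-5-oxo-2,5-dihydrofuran-3-carbaldehyde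
Conditions: O3, CH2Cl2, −78 °C; Me2S, −78 °C → rt
Reagents that add atoms: ozone [O-][O+]=O
Why: Ozonolysis with reductive work-up cleaves the terminal vinyl group selectively, because the tetrasubstituted ring alkene is deactivated by conjugation with the lactone carbonyl.

Step 8
Reactants: 6 (S)-6-hydroxy-7,7-dimethoxy-6-methylhept-3-yn-2-one; 10 4-[(tert-butyldimethylsilyloxy)methyl]-5-oxo-2,5-dihydrofuran-3-carbaldehyde
Product: 11 3-[(tert-butyldimethylsilyloxy)methyl]-4-[(1S,7S)-1,7-dihydroxy-8,8-dimethoxy-7-methyl-3-oxooct-4-yn-1-yl]furan-2(5H)-one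
Conditions: Ipc2BCl (2.2 equiv, used as whichever enantiomer delivers the 8S carbinol), Et3N, Et2O, −78 → 0 °C; 10, −78 → −20 °C; MeOH, pH 7 buffer, H2O2, 0 °C
Reagents that add atoms: none
Why: Paterson-type boron aldol in which the Ipc2B enolate of the methyl ketone adds under reagent control to the Si face of the non-enolisable aldehyde through a cyclic transition state to give the 8S carbinol, while the non-basic conditions leave the acidic butenolide CH2 alone.

Step 9
Reactants: 11 3-[(tert-butyldimethylsilyloxy)methyl]-4-[(1S,7S)-1,7-dihydroxy-8,8-dimethoxy-7-methyl-3-oxooct-4-yn-1-yl]furan-2(5H)-one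
Product: 12 3-[(tert-butyldimethylsilyloxy)methyl]-4-[(1S,3R,7S)-1,3,7-trihydroxy-8,8-dimethoxy-3,7-dimethyloct-4-yn-1-yl]furan-2(5H)-one
Conditions: MeMgBr (4 equiv), CH2Cl2–Et2O, −78 °C (inverse addition); aq. NH4Cl
Reagents that add atoms: methylmagnesium bromide C[Mg]Br
Why: Chelation-controlled Grignard 1,2-addition (1,3-induction) in which the magnesium alkoxide at C8 chelates the ynone carbonyl and external MeMgBr attacks the face opposite the C7 substituent, giving the 8,10-syn diol (10R) faster than lactone attack or oxa-Michael closure at −78 °C.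

Step 10
Reactants: 12 3-[(tert-butyldimethylsilyloxy)methyl]-4-[(1S,3R,7S)-1,3,7-trihydroxy-8,8-dimethoxy-3,7-dimethyloct-4-yn-1-yl]furan-2(5H)-one
Product: 13 (1S,3R,7S)-1-{4-[(tert-butyldimethylsilyloxy)methyl]-5-oxo-2,5-dihydrofuran-3-yl}-3,7-dihydroxy-8,8-dimethoxy-3,7-dimethyloct-4-yn-1-yl methacrylate
Conditions: methacrylic anhydride, Et3N, DMAP (cat.), CH2Cl2, 0 °C
Reagents that add atoms: methacrylic anhydride C=C(C)C(=O)OC(=O)C(C)=C
Why: DMAP-catalysed acylation of the only secondary hydroxyl (C8), since the two tertiary alcohols do not react under these conditions.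

Step 11
Reactants: 13 (1S,3R,7S)-1-{4-[(tert-butyldimethylsilyloxy)methyl]-5-oxo-2,5-dihydrofuran-3-yl}-3,7-dihydroxy-8,8-dimethoxy-3,7-dimethyloct-4-yn-1-yl methacrylate
Product: 14 (1S,3R,7S)-3,7-dihydroxy-1-[4-(hydroxymethyl)-5-oxo-2,5-dihydrofuran-3-yl]-3,7-dimethyl-8-oxooct-4-yn-1-yl methacrylate
Conditions: 2 M HCl, THF, 35 °C
Reagents that add atoms: water O
Why: Acid hydrolysis cleaves the dimethyl acetal and the primary silyl ether together, while esters, lactone and tertiary alcohols survive and the quaternary α-carbon of the new aldehyde cannot epimerise.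

Step 12
Reactants: 14 (1S,3R,7S)-3,7-dihydroxy-1-[4-(hydroxymethyl)-5-oxo-2,5-dihydrofuran-3-yl]-3,7-dimethyl-8-oxooct-4-yn-1-yl methacrylate
Product: 18 (4S,8S,10R,5E)-13-acetoxy-10-hydroxy-8-methacryloyloxy-1,4-epoxygermacra-1,5,7(11)-trien-12,6-olide (CNP0394509.2), via dihydrofuran aldehyde 15 (not isolated), via macrocyclic aldol adduct 16 (not isolated), via diacetate 17 (not isolated)
Conditions: (Ph3P)AuNTf2 (3 mol %), 4 Å MS, CH2Cl2, rt; dilute to 1 mM, DBU, 0 °C → rt; Ac2O, DMAP, rt
Reagents that add atoms: acetic anhydride CC(=O)OC(C)=O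
Why: Proposed new method: the gold catalyst activates the alkyne for 5-endo-dig attack by the C4 hydroxyl (the only hydroxyl that can reach C1), giving the 2,3-dihydrofuran that turns the aldehyde and the butenolide arm toward each other; DBU then forms the butenolide dienolate (the free C13 hydroxyl is not a leaving group), whose γ-carbon adds to the non-enolisable aldehyde to close the ten-membered carbocycle; acetylation of the new C5 hydroxyl and the primary C13 hydroxyl followed by E1cB loss of the C5 acetate gives the C5=C6 bond in the only geometry the bicycle allows (C4 cis to C7), after which no γ-hydrogen remains and the 13-acetate is base-stable, with C4, C8 and C10 untouched; the closest known reactions are the gold-catalysed cycloisomerisation of homopropargylic alcohols and the vinylogous aldol condensation of butenolides with aldehydes.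

**Compound list**

1 | 2-methylprop-2-en-1-ol | C=C(C)CO | starting material
2 | (R)-(2-methyloxiran-2-yl)methanol | C[C@@]1(CO)CO1 | intermediate
3 | (S)-2-methylpent-4-yne-1,2-diol | C[C@@](O)(CO)CC#C | intermediate
4 | (S)-2-hydroxy-2-methylpent-4-ynal (not isolated) | C[C@@](O)(C=O)CC#C | intermediate
5 | (S)-1,1-dimethoxy-2-methylpent-4-yn-2-ol | C[C@@](O)(C(OC)OC)CC#C | intermediate
6 | (S)-6-hydroxy-7,7-dimethoxy-6-methylhept-3-yn-2-one | C[C@@](O)(C(OC)OC)CC#CC(C)=O | intermediate
7 | but-2-yne-1,4-diol | OCC#CCO | starting material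
8 | 3-(hydroxymethyl)-4-vinylfuran-2(5H)-one | O=C1OCC(C=C)=C1CO | intermediate
9 | 3-[(tert-butyldimethylsilyloxy)methyl]-4-vinylfuran-2(5H)-one | O=C1OCC(C=C)=C1CO[Si](C)(C)C(C)(C)C | intermediate
10 | 4-[(tert-butyldimethylsilyloxy)methyl]-5-oxo-2,5-dihydrofuran-3-carbaldehyde | O=CC1=C(CO[Si](C)(C)C(C)(C)C)C(=O)OC1 | intermediate
11 | 3-[(tert-butyldimethylsilyloxy)methyl]-4-[(1S,7S)-1,7-dihydroxy-8,8-dimethoxy-7-methyl-3-oxooct-4-yn-1-yl]furan-2(5H)-one | COC(OC)[C@@](C)(O)CC#CC(=O)C[C@H](O)C1=C(CO[Si](C)(C)C(C)(C)C)C(=O)OC1 | intermediate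
12 | 3-[(tert-butyldimethylsilyloxy)methyl]-4-[(1S,3R,7S)-1,3,7-trihydroxy-8,8-dimethoxy-3,7-dimethyloct-4-yn-1-yl]furan-2(5H)-one | COC(OC)[C@@](C)(O)CC#C[C@](C)(O)C[C@H](O)C1=C(CO[Si](C)(C)C(C)(C)C)C(=O)OC1 | intermediate
13 | (1S,3R,7S)-1-{4-[(tert-butyldimethylsilyloxy)methyl]-5-oxo-2,5-dihydrofuran-3-yl}-3,7-dihydroxy-8,8-dimethoxy-3,7-dimethyloct-4-yn-1-yl methacrylate | COC(OC)[C@@](C)(O)CC#C[C@](C)(O)C[C@H](OC(=O)C(C)=C)C1=C(CO[Si](C)(C)C(C)(C)C)C(=O)OC1 | intermediate
14 | (1S,3R,7S)-3,7-dihydroxy-1-[4-(hydroxymethyl)-5-oxo-2,5-dihydrofuran-3-yl]-3,7-dimethyl-8-oxooct-4-yn-1-yl methacrylate | O=C[C@@](C)(O)CC#C[C@](C)(O)C[C@H](OC(=O)C(C)=C)C1=C(CO)C(=O)OC1 | intermediate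
15 | (1S,3R)-3-[(5S)-5-formyl-5-methyl-4,5-dihydrofuran-2-yl]-3-hydroxy-1-[4-(hydroxymethyl)-5-oxo-2,5-dihydrofuran-3-yl]butyl methacrylate (not isolated) | O=C[C@]1(C)CC=C(O1)[C@](C)(O)C[C@H](OC(=O)C(C)=C)C2=C(CO)C(=O)OC2 | intermediate
16 | (4S,8S,10R)-5,10,13-trihydroxy-8-methacryloyloxy-1,4-epoxygermacra-1,7(11)-dien-12,6-olide, C5/C6 epimer mixture (not isolated) | C=C(C)C(=O)O[C@H]1C[C@@](C)(O)C2=CC[C@@](C)(C(O)C3OC(=O)C(CO)=C31)O2 | intermediate
17 | (4S,8S,10R)-5,13-diacetoxy-10-hydroxy-8-methacryloyloxy-1,4-epoxygermacra-1,7(11)-dien-12,6-olide, C5/C6 epimer mixture (not isolated) | C=C(C)C(=O)O[C@H]1C[C@@](C)(O)C2=CC[C@@](C)(C(OC(C)=O)C3OC(=O)C(COC(C)=O)=C31)O2 | intermediate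
18 | (4S,8S,10R,5E)-13-acetoxy-10-hydroxy-8-methacryloyloxy-1,4-epoxygermacra-1,5,7(11)-trien-12,6-olide (CNP0394509.2) | C=C(C)C(=O)O[C@H]1C[C@@](C)(O)C2=CC[C@@](C)(/C=C3/OC(=O)C(COC(C)=O)=C31)O2 | target

**Step count and risks**

Total steps: 12. Longest linear sequence: 9 (steps 1–4, then 8–12).

Steps most likely to fail:

Step 12. The ten-membered ring must close by a direct vinylogous aldol at high dilution in competition with oligomerisation and retro-aldol, and the sensitive hydroxy aldehyde 14 must survive the gold stage. Fallback: give up the one-pot and the base-generated dienolate. Setting out from 14, the gold stage is run alone and the dihydrofuran aldehyde 15 is isolated. TMSOTf/Et3N converts it into the tris(trimethylsilyl) silyloxyfuran F1. BF3·OEt2 at 1 mM then closes the ring by an intramolecular vinylogous Mukaiyama aldol (Lewis-acid activation of the aldehyde, neutral silyl dienol ether as nucleophile). The citric acid work-up removes the silyl groups to give 16, where the route is rejoined; 16 is acetylated and eliminated (Ac2O, DMAP, DBU) by way of 17 to 18.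

Step 8. The formyl butenolide 10 is both an electrophile and a latent nucleophile, and the enantioselectivity of methyl-ketone boron aldols is only moderate. Fallback: replace the chiral boron enolate by catalyst control. Setting out from 6, TMSOTf/Et3N gives the bis(trimethylsilyl) enol silane F2, which is added to 10 in a Lewis-base-catalysed enantioselective Mukaiyama aldol (SiCl4, chiral bisphosphoramide, −78 °C). Acidic methanol work-up cleaves both trimethylsilyl groups and the route is rejoined at 11.

Step 9. The β-hydroxy ynone 11 can close to a dihydropyranone by oxa-Michael addition, MeMgBr can touch the lactone, and the diastereoselectivity rests on chelation. Fallback: reverse the order in which the two carbon groups reach C10. Setting out from 10, a (+)-Ipc2BCl aldol with acetone (the other enantiomer of the reagent is used if the sense proves opposite) gives the methyl ketone F3. The alkynyl group of 5 is then added as its alkynyltitanium triisopropoxide (5, n-BuLi, ClTi(OiPr)3). Exchange of the reagent onto the C8 hydroxyl and intramolecular alkynyl delivery through a chair transition state gives the same 8,10-syn diol, so the route is rejoined at 12 without ever forming the ynone.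

Further compounds
F1 | step 12 | (1S,3R)-3-[(5S)-5-formyl-5-methyl-4,5-dihydrofuran-2-yl]-3-(trimethylsilyloxy)-1-{5-(trimethylsilyloxy)-4-[(trimethylsilyloxy)methyl]furan-3-yl}butyl methacrylate | O=C[C@]1(C)CC=C(O1)[C@](C)(O[Si](C)(C)C)C[C@H](OC(=O)C(C)=C)c2coc(O[Si](C)(C)C)c2CO[Si](C)(C)C
F2 | step 8 | (S)-7,7-dimethoxy-6-methyl-2,6-bis(trimethylsilyloxy)hept-1-en-3-yne | C=C(O[Si](C)(C)C)C#CC[C@](C)(O[Si](C)(C)C)C(OC)OC
F3 | step 9 | (S)-3-[(tert-butyldimethylsilyloxy)methyl]-4-(1-hydroxy-3-oxobutyl)furan-2(5H)-one | CC(=O)C[C@H](O)C1=C(CO[Si](C)(C)C(C)(C)C)C(=O)OC1
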